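The readings come from a simulation with constants of no real substance; the scatter is artificial.

The closed, stirred vessel holds a solid reagent under a solution, and its protic impurity lies above the blue run and below the red run.

| flask | starting material | solid reagent | protic impurity | remark | time |
|---|---|---|---|---|---|
| blue | 0.20 M | 0.22 M | 0.13 M | run made earlier |  |
| red | 0.20 M | 0.22 M | 0.30 M | run made earlier |  |
| flask | 0.20 M | 0.220 M | 0.200 M |  | 15 d |

| run | time / d | starting material / % | target / % |
|---|---|---|---|
| blue | 2.08 | 23 | 38 |
| blue | 5.00 | 2 | 58 |
| blue | 10.0 | 0 | 58 |
| blue | 15.0 | 0 | 57 |
| red | 2.08 | 7 | 28 |
| red | 5.00 | 0 | 31 |
| red | 10.0 | 2 | 31 |
| red | 15.0 | 0 | 34 |

(standard deviation of a reading: 1.5 percentage points)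

- solid reagent is a solid; its amount is given per volume of the solution
- the analysis behind the earlier runs scatters by 1.5 percentage points, standard deviation
- at the start none of the solid reagent is in solution
- the reaction counts as stopped when no species that holds the starting material changes by six tenths of a point or more over the second half of the time

1. why nothing more happens at 15 d, or that something still does (for what has run out or reacted, a solid counts together with what of it has only dissolved) (it is still moving / all of the starting material has reacted / the partner has run out first)
2. conversion of starting material at 15 d
3. amount of target at 15 d, in percent of the starting material charged

Red carries more impurity than blue and plateaus lower, at 32.0% of target against 57.7%, each averaged from 5.00 d on. One chemist draws a straight line between the runs, assumes no stoichiometry, and gets 47.1% for this flask.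

The other compares rates at one moment. Let one unit of impurity be spent for each unit of starting material lost to it, and let target formed per starting material lost to impurity be a constant divided by the impurity present at that moment, so the comparison drifts toward target as impurity is spent. Summed over a run, target then equals that constant times ln(impurity charged / impurity left), the impurity left being taken as its charge less the starting material not read as target. The blue readings give 0.109 M and the red readings 0.106 M, so their mean 0.108 M is read as the split constant, a selectivity factor in concentration units.

The forecast takes the second side: all of the starting material has reacted, conversion 100%, target 44.5%, within 41% to 49%, and “the reagent should not run short”. My own reckoning is a different one: taking the impurity left that the forecast's target implies, the split constant returns 43.6%, near the forecast's number but not the same.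

The flask gives: all of the starting material has reacted, conversion 100%, target 45.0%.

    starting material + 2 partner → side product (k = 0.0790 M⁻² h⁻¹)
    starting material + partner → target (k = 0.730 M⁻¹ h⁻¹)
    starting material + protic impurity → quenched substrate (k = 0.150 M⁻¹ h⁻¹)
    solid reagent ⇌ partner, rate k4*(cs4 - [partner]) while solid is left; crystals form when [partner] > cs4 (solubility = 0.110 M, k = 0.0260 h⁻¹)

For this flask the line stands 2.1 percentage points high; target moves 5 points at 0.171 M and at 0.233 M of impurity, and that short span is where I would trust a line. The split constant with the impurity left returns 42.8% against 45.0% for this flask, and 29.4% against 28.4% for the neighbouring flask with 0.34 M of protic impurity. In the neighbouring flask with 0.80 M of starting material, 47.5% stays unreacted at 15.0 d, with partner at 0 M. This flask is at rest: left ten times as long, to 150 d, it changes target by 0 points.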